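**Plan**

1. Numbering: phthalide C3; tether C1′–C6′; spiroketal ring A = O1/C2/C3/C4/C5 (tether on C2), ring B = C5/O6/C7/C8/C9 (methyl on C7). Retrosynthesis cuts the O6–C5 bond of ring B first (C–H oxidation transform, back to a C5–H oxolane with an (R)-3-hydroxybutyl chain), then C5–C9 (alkynylation of a ring A oxocarbenium ion), C2′=C3′ (cross-metathesis) and the aryl–C1 bond of the phthalide (carboxylation).
2. Forward: the benzene ring is bought and the phthalide lactone is closed in step 3. Ring A is carried in from a chiral-pool γ-butyrolactone (steps 4–6). The tether is joined in step 7, the C7–C9 chain in step 9, all unsaturation is removed in step 10, and ring B is closed last in step 11.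
3. Stereochemistry: C3 (R) from a Brown allylboration (reagent control); C2 (R) from the (S)-tosyloxymethyl butyrolactone; C7 (R) from (R)-but-3-yn-2-ol; spiro C5 (S) is set in the key step.
4. Enabling feature: C5 is the δ-carbon of the C7 oxygen (O6–C7–C8–C9–C5) and bears the ring A oxygen O1. Its hydrogen is therefore the only one within 1,5-reach of an O6 radical, and the radical formed is oxidized to an oxocarbenium ion. The C5 configuration of the precursor is irrelevant, so C5 travels through the route as an inert ether C–H and never as a ketone.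

Key step: step 11

Remark: 8, 13, but-3-enylmagnesium bromide and (+)-Ipc2B(allyl) are taken as commercial; compounds 10–12 and 17–19 are carried as mixtures at the carbon that becomes C5 (SMILES leave it open), and 12 and 17 as E/Z mixtures.

**Route**

Step 1
Reactants: 1 3,5-dimethoxybenzaldehyde
Product: 2 2-bromo-3,5-dimethoxybenzaldehyde
Conditions: NBS (1.05 equiv), MeCN, 0 °C to rt
Reagents that add atoms: N-bromosuccinimide, O=C1CCC(=O)N1Br
Why: Electrophilic aromatic bromination, which for this aldehyde goes to the position ortho to the formyl group and para to a methoxy group because the site between the two methoxy groups is more hindered.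

Step 2
Reactants: 2 2-bromo-3,5-dimethoxybenzaldehyde
Product: 4 (1R)-1-(2-bromo-3,5-dimethoxyphenyl)but-3-en-1-ol, via borinate ester 3 (not isolated)
Conditions: (+)-Ipc2B(allyl) (1.3 equiv, 1 M in pentane), Et2O, −78 °C; then 3 M NaOH, 30% H2O2, rt
Reagents that add atoms: (+)-B-allyldiisopinocampheylborane, C=CCB([C@H]1C[C@H]2C[C@@H]([C@@H]1C)C2(C)C)[C@H]1C[C@H]2C[C@@H]([C@@H]1C)C2(C)C
Why: Brown asymmetric allylboration through a chair six-membered transition state, in which the reagent of the (−)-α-pinene series delivers allyl to the Re face of aryl aldehydes and so sets the (R)-carbinol that becomes C3.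

Step 3
Reactants: 4 (1R)-1-(2-bromo-3,5-dimethoxyphenyl)but-3-en-1-ol
Product: 7 (3R)-5,7-dimethoxy-3-(prop-2-en-1-yl)-2-benzofuran-1(3H)-one, via dilithio species 5 (not isolated), via hydroxy acid 6 (not isolated)
Conditions: n-BuLi (2.2 equiv), THF, −78 °C; CO2 (gas), −78 °C; 2 M HCl, rt
Reagents that add atoms: carbon dioxide, O=C=O
Why: Alkoxide formation and bromine–lithium exchange give an aryllithium that is carboxylated at −78 °C (cold enough to stop 5-exo carbolithiation of the alkene), and the hydroxy acid lactonizes on acidification by acyl substitution, so the carbinol C–O bond and its configuration are retained.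

Step 4
Reactants: 8 [(2S)-5-oxooxolan-2-yl]methyl 4-methylbenzenesulfonate
Product: 9 (5R)-5-(pent-4-en-1-yl)oxolan-2-one
Conditions: but-3-enylMgBr (2.4 equiv), CuI (1.2 equiv), THF, −40 °C (forms (but-3-enyl)2CuMgBr); then 8, −40 to −15 °C; aq NH4Cl
Reagents that add atoms: but-3-enylmagnesium bromide, C=CCC[Mg]Br
Why: SN2 displacement of the primary tosylate by a homocuprate (organocopper substitution), soft enough to spare the lactone carbonyl at low temperature; no bond to the stereocentre is touched and the descriptor changes from S to R only because the CIP priorities change.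

Step 5
Reactants: 9 (5R)-5-(pent-4-en-1-yl)oxolan-2-one
Product: 10 (5R)-5-(pent-4-en-1-yl)oxolan-2-ol
Conditions: i-Bu2AlH (1.1 equiv), CH2Cl2, −78 °C; aq potassium sodium tartrate
Reagents that add atoms: none
Why: Low-temperature DIBAL-H half-reduction of a γ-lactone, which stops at the lactol because the tetrahedral aluminium alkoxide survives until work-up; the terminal alkene is inert.

Step 6
Reactants: 10 (5R)-5-(pent-4-en-1-yl)oxolan-2-ol
Product: 11 (5R)-2-(benzenesulfonyl)-5-(pent-4-en-1-yl)oxolane
Conditions: PhSO2H (1.5 equiv), CaCl2 (powder), CH2Cl2, rt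
Reagents that add atoms: benzenesulfinic acid, OS(=O)c1ccccc1
Why: Acid-mediated anomeric substitution (lactol to α-sulfonyl ether via the oxocarbenium ion, sulfur-bound product), which stores the future spiro carbon at the aldehyde oxidation level in a form inert to ruthenium alkylidenes; both anomers are usable.

Step 7
Reactants: 7 (3R)-5,7-dimethoxy-3-(prop-2-en-1-yl)-2-benzofuran-1(3H)-one; 11 (5R)-2-(benzenesulfonyl)-5-(pent-4-en-1-yl)oxolane
Product: 12 (3R)-3-{6-[(2R)-5-(benzenesulfonyl)oxolan-2-yl]hex-2-en-1-yl}-5,7-dimethoxy-2-benzofuran-1(3H)-one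
Conditions: second-generation Grubbs catalyst RuCl2(H2IMes)(PCy3)(=CHPh) (5 mol%), 7 (2.5 equiv), CH2Cl2, 40 °C, argon sweep
Reagents that add atoms: none
Why: Olefin cross-metathesis between two unhindered monosubstituted alkenes, driven by loss of ethylene and by the excess of 7 (its self-metathesis dimer can be resubmitted); lactone, sulfone and ether groups are tolerated and the alkene geometry is irrelevant.

Step 8
Reactants: 13 (2R)-but-3-yn-2-ol
Product: 14 ({[(2R)-but-3-yn-2-yl]oxy}methyl)benzene
Conditions: NaH (1.05 equiv), BnBr (1.1 equiv), n-Bu4NI (cat.), THF, 0 °C to rt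
Reagents that add atoms: benzyl bromide, BrCc1ccccc1
Why: Williamson ether synthesis at oxygen (the alkoxide forms in preference to the acetylide), which leaves the C–O stereocentre untouched; benzyl is chosen so that step 10 removes it without an extra operation.

Step 9
Reactants: 12 (3R)-3-{6-[(2R)-5-(benzenesulfonyl)oxolan-2-yl]hex-2-en-1-yl}-5,7-dimethoxy-2-benzofuran-1(3H)-one; 14 ({[(2R)-but-3-yn-2-yl]oxy}methyl)benzene
Product: 17 (3R)-3-{6-[(2R)-5-[(3R)-3-(benzyloxy)but-1-yn-1-yl]oxolan-2-yl]hex-2-en-1-yl}-5,7-dimethoxy-2-benzofuran-1(3H)-one, via lithium acetylide 15 (not isolated), via alkynylzinc bromide 16 (not isolated)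
Conditions: 14 (2.6 equiv), n-BuLi (2.5 equiv), THF, −78 °C; ZnBr2 (3 equiv), 0 °C; then 12, THF, rt
Reagents that add atoms: none
Why: Lewis acid-assisted substitution of an anomeric sulfone by an organozinc: ZnBr2 ionizes the C–S bond and the alkynylzinc captures the ring A oxocarbenium ion, while the weakly basic zinc acetylide leaves the phthalide and the α-sulfonyl hydrogen alone; the configuration created at this carbon is of no consequence.

Step 10
Reactants: 17 (3R)-3-{6-[(2R)-5-[(3R)-3-(benzyloxy)but-1-yn-1-yl]oxolan-2-yl]hex-2-en-1-yl}-5,7-dimethoxy-2-benzofuran-1(3H)-one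
Product: 18 (3R)-3-{6-[(2R)-5-[(3R)-3-hydroxybutyl]oxolan-2-yl]hexyl}-5,7-dimethoxy-2-benzofuran-1(3H)-one
Conditions: H2 (1 atm), 10% Pd/C, EtOAc–EtOH, rt
Reagents that add atoms: none
Why: Heterogeneous catalytic hydrogenation saturates the alkene and the alkyne and then hydrogenolyses the benzyl ether in one operation, unmasking the C7 hydroxyl; the aryl methyl ethers and the lactone are expected to survive neutral conditions at 1 atm.

Step 11
Reactants: 18 (3R)-3-{6-[(2R)-5-[(3R)-3-hydroxybutyl]oxolan-2-yl]hexyl}-5,7-dimethoxy-2-benzofuran-1(3H)-one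
Product: 20 (3R)-5,7-dimethoxy-3-{6-[(2R,5S,7R)-7-methyl-1,6-dioxaspiro[4.4]nonan-2-yl]hexyl}-2-benzofuran-1(3H)-one, via hypoiodite 19 (not isolated)
Conditions: PhI(OAc)2 (1.3 equiv), I2 (0.6 equiv), cyclohexane–CH2Cl2, visible light (tungsten lamp), 15–20 °C; aq Na2S2O3; C5 epimers separated on silica, the unwanted one re-equilibrated (PPTS cat., CH2Cl2) and recycled
Reagents that add atoms: none
Why: Acetyl hypoiodite (from PhI(OAc)2 and I2) turns the C7 hydroxyl into hypoiodite 19, visible light cleaves its O–I bond, the O6 radical removes the C5 hydrogen of ring A by 1,5-hydrogen transfer through a six-membered transition state, and the α-alkoxy radical is oxidized by iodine to the ring A oxocarbenium ion, which the regenerated C7 hydroxyl captures. The closest known reaction type is the Suárez hypoiodite reaction, the alkoxy-radical hydrogen abstraction and oxidative cyclization that converts hydroxyalkyl cyclic ethers into spiroketals. Ring B is closed in a 5-exo-trig mode by attack of O6 on C5 of the C5=O1 oxocarbenium unit. The only new stereocentre is spiro C5: both C5 epimers of 18 converge on one planar cation, and O6 is expected to add anti to the C2 hexyl chain, which gives the target epimer (both ring substituents anti to the oxygen of the other ring); the bias in a 5,5-spiroketal is expected to be modest, hence the epimer recycling. Site selectivity is secured by the substrate, since the C5 hydrogen is the only one δ to O6 and the weakest C–H within reach, while C2, C3 and C7 keep their configuration because none of their bonds is broken. Chemoselectivity over iodination of the aromatic ring rests on fast O-iodination of the alcohol and on deactivation of the dimethoxyarene by the lactone carbonyl.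

**Compound list**

1 | 3,5-dimethoxybenzaldehyde | COc1cc(OC)cc(C=O)c1 | starting material
2 | 2-bromo-3,5-dimethoxybenzaldehyde | COc1cc(OC)c(Br)c(C=O)c1 | intermediate
3 | (1R)-1-(2-bromo-3,5-dimethoxyphenyl)but-3-en-1-yl diisopinocampheylborinate | COc1cc(OC)c(Br)c(c1)[C@H](OB([C@H]2C[C@H]3C[C@@H]([C@@H]2C)C3(C)C)[C@H]2C[C@H]3C[C@@H]([C@@H]2C)C3(C)C)CC=C | intermediate (not isolated)
4 | (1R)-1-(2-bromo-3,5-dimethoxyphenyl)but-3-en-1-ol | COc1cc(OC)c(Br)c(c1)[C@H](O)CC=C | intermediate
5 | lithium (1R)-1-(2-lithio-3,5-dimethoxyphenyl)but-3-en-1-olate | COc1cc(OC)c([Li])c(c1)[C@H](O[Li])CC=C | intermediate (not isolated)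
6 | 2-[(1R)-1-hydroxybut-3-en-1-yl]-4,6-dimethoxybenzoic acid | COc1cc(OC)c(C(=O)O)c(c1)[C@H](O)CC=C | intermediate (not isolated)
7 | (3R)-5,7-dimethoxy-3-(prop-2-en-1-yl)-2-benzofuran-1(3H)-one | COc1cc(OC)c2c(c1)[C@@H](CC=C)OC2=O | intermediate
8 | [(2S)-5-oxooxolan-2-yl]methyl 4-methylbenzenesulfonate | Cc1ccc(cc1)S(=O)(=O)OC[C@@H]1CCC(=O)O1 | starting material
9 | (5R)-5-(pent-4-en-1-yl)oxolan-2-one | C=CCCC[C@@H]1CCC(=O)O1 | intermediate
10 | (5R)-5-(pent-4-en-1-yl)oxolan-2-ol (anomers) | C=CCCC[C@@H]1CCC(O)O1 | intermediate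
11 | (5R)-2-(benzenesulfonyl)-5-(pent-4-en-1-yl)oxolane (C2 epimers) | C=CCCC[C@@H]1CCC(O1)S(=O)(=O)c1ccccc1 | intermediate
12 | (3R)-3-{6-[(2R)-5-(benzenesulfonyl)oxolan-2-yl]hex-2-en-1-yl}-5,7-dimethoxy-2-benzofuran-1(3H)-one | COc1cc(OC)c2c(c1)[C@@H](CC=CCCC[C@@H]1CCC(O1)S(=O)(=O)c1ccccc1)OC2=O | intermediate
13 | (2R)-but-3-yn-2-ol | C#C[C@@H](C)O | starting material
14 | ({[(2R)-but-3-yn-2-yl]oxy}methyl)benzene | C#C[C@@H](C)OCc1ccccc1 | intermediate
15 | [(3R)-3-(benzyloxy)but-1-yn-1-yl]lithium | [Li]C#C[C@@H](C)OCc1ccccc1 | intermediate (not isolated)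
16 | [(3R)-3-(benzyloxy)but-1-yn-1-yl]zinc bromide | Br[Zn]C#C[C@@H](C)OCc1ccccc1 | intermediate (not isolated)
17 | (3R)-3-{6-[(2R)-5-[(3R)-3-(benzyloxy)but-1-yn-1-yl]oxolan-2-yl]hex-2-en-1-yl}-5,7-dimethoxy-2-benzofuran-1(3H)-one | COc1cc(OC)c2c(c1)[C@@H](CC=CCCC[C@@H]1CCC(O1)C#C[C@@H](C)OCc1ccccc1)OC2=O | intermediate
18 | (3R)-3-{6-[(2R)-5-[(3R)-3-hydroxybutyl]oxolan-2-yl]hexyl}-5,7-dimethoxy-2-benzofuran-1(3H)-one | COc1cc(OC)c2c(c1)[C@@H](CCCCCC[C@@H]1CCC(O1)CC[C@@H](C)O)OC2=O | intermediate
19 | hypoiodite of 18 (O–I in place of the O–H of the hydroxybutyl chain) | COc1cc(OC)c2c(c1)[C@@H](CCCCCC[C@@H]1CCC(O1)CC[C@@H](C)OI)OC2=O | intermediate (not isolated)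
20 | (3R)-5,7-dimethoxy-3-{6-[(2R,5S,7R)-7-methyl-1,6-dioxaspiro[4.4]nonan-2-yl]hexyl}-2-benzofuran-1(3H)-one | COc1cc(OC)c2c(c1)[C@@H](CCCCCC[C@@H]1CC[C@]3(CC[C@@H](C)O3)O1)OC2=O | target

**Count and risks**

Total steps: 11. Longest linear sequence: 7 (steps 1, 2, 3, 7, 9, 10, 11; the lactone branch 4, 5, 6, 7, 9, 10, 11 is equally long).

Step 11. What may go wrong: electrophilic iodination of the dimethoxybenzene ring by acetyl hypoiodite in competition with O-iodination, and weak facial discrimination in the capture of the oxocarbenium ion. Fallback (sets out from 7 and 9, returns at 20):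
- Cross-metathesis of 7 with lactone 9 under the step 7 conditions would give the bis-lactone (3R)-5,7-dimethoxy-3-{6-[(2R)-5-oxooxolan-2-yl]hex-2-en-1-yl}-2-benzofuran-1(3H)-one F1.
- Lithium acetylide 15 with BF3·OEt2 in THF at −78 °C should add to the aliphatic γ-lactone in preference to the deactivated aryl lactone and give the hydroxy ynone (3R)-3-[(7R,13R)-13-(benzyloxy)-7-hydroxy-10-oxotetradec-2-en-11-yn-1-yl]-5,7-dimethoxy-2-benzofuran-1(3H)-one F2.
- H2 over Pd/C would give the keto diol (3R)-3-[(7R,13R)-7,13-dihydroxy-10-oxotetradecyl]-5,7-dimethoxy-2-benzofuran-1(3H)-one F3.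
- Camphorsulfonic acid in CH2Cl2 would close ring A as the hemiketal and then ring B by loss of water, returning to 20 under thermodynamic control with no iodine electrophile present.

Step 9. What may go wrong: loss of benzenesulfinic acid from the oxolanyl sulfone to a dihydrofuran, or hydrolysis back to the lactol, outrunning C–C bond formation. Fallback (sets out from 9 and 14, used as 15, and from 7; returns at 17):
- 15 adds to lactone 9 (THF, −78 °C) to give the hydroxy ynone (2R,8R)-2-(benzyloxy)-8-hydroxytridec-12-en-3-yn-5-one F4.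
- Ionic hydrogenation of its cyclic hemiketal form (Et3SiH, BF3·OEt2, CH2Cl2–MeCN, −40 °C) gives (5R)-2-[(3R)-3-(benzyloxy)but-1-yn-1-yl]-5-(pent-4-en-1-yl)oxolane F5.
- Cross-metathesis of F5 with 7 returns to 17; the internal alkyne sits between two branched carbons and should be spared by the catalyst.

Step 10. What may go wrong: C–O hydrogenolysis at the propargylic and allylic positions while the alkyne is being saturated (opening of ring A or loss of the C7 oxygen), made worse by the long exposure needed for debenzylation. Fallback (sets out from 17, returns at 18):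
- Diimide (from 2-nitrobenzenesulfonylhydrazide and Et3N, CH2Cl2, rt, repeated charges) saturates the alkene and the alkyne without a metal surface and gives the benzyl ether (3R)-3-{6-[(2R)-5-[(3R)-3-(benzyloxy)butyl]oxolan-2-yl]hexyl}-5,7-dimethoxy-2-benzofuran-1(3H)-one F6.
- With no allylic or propargylic C–O bond left, a short hydrogenolysis over Pd(OH)2/C then returns to 18.

Further compounds
F1 | step 11 | (3R)-5,7-dimethoxy-3-{6-[(2R)-5-oxooxolan-2-yl]hex-2-en-1-yl}-2-benzofuran-1(3H)-one | COc1cc(OC)c2c(c1)[C@@H](CC=CCCC[C@@H]1CCC(=O)O1)OC2=O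
F2 | step 11 | (3R)-3-[(7R,13R)-13-(benzyloxy)-7-hydroxy-10-oxotetradec-2-en-11-yn-1-yl]-5,7-dimethoxy-2-benzofuran-1(3H)-one | COc1cc(OC)c2c(c1)[C@@H](CC=CCCC[C@@H](O)CCC(=O)C#C[C@@H](C)OCc1ccccc1)OC2=O
F3 | step 11 | (3R)-3-[(7R,13R)-7,13-dihydroxy-10-oxotetradecyl]-5,7-dimethoxy-2-benzofuran-1(3H)-one | COc1cc(OC)c2c(c1)[C@@H](CCCCCC[C@@H](O)CCC(=O)CC[C@@H](C)O)OC2=O
F4 | step 9 | (2R,8R)-2-(benzyloxy)-8-hydroxytridec-12-en-3-yn-5-one | C=CCCC[C@@H](O)CCC(=O)C#C[C@@H](C)OCc1ccccc1
F5 | step 9 | (5R)-2-[(3R)-3-(benzyloxy)but-1-yn-1-yl]-5-(pent-4-en-1-yl)oxolane | C=CCCC[C@@H]1CCC(O1)C#C[C@@H](C)OCc1ccccc1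
F6 | step 10 | (3R)-3-{6-[(2R)-5-[(3R)-3-(benzyloxy)butyl]oxolan-2-yl]hexyl}-5,7-dimethoxy-2-benzofuran-1(3H)-one | COc1cc(OC)c2c(c1)[C@@H](CCCCCC[C@@H]1CCC(O1)CC[C@@H](C)OCc1ccccc1)OC2=O
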